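**Retrosynthetic overview**

1. The target is a 7-endo type B PPAP. Bicyclo[3.3.1]nonane locants are used: C1 and C5 are the bridgeheads, C9 the bridging ketone, C2–C3–C4 the aroyl-bearing tricarbonyl bridge, C8 the CMe2 carbon and C7 the carbon with the geranyl group; ring A is C1, C9, C5, C6, C7, C8 and ring B is C1, C2, C3, C4, C5, C9. The last disconnections are the phenol silyl ether and the C7–CH2 bond of the geranyl group, made by exo-face hydroboration of a 7-methylidene bicycle and B-alkyl Suzuki–Miyaura coupling with an (E)-vinyl iodide.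
2. Key disconnection: rings A and B are both opened at C5–C9 and C3–C4, leading back to a monocyclic (3R)-3,3-disubstituted 6-aryl-pyran-2,4-dione (a vinylogous anhydride) that carries an α-prenyl ester side chain.
3. Enabling feature: the carbonyl carbons C9, C2 and C4 alternate with C1, C3 and C5 around ring B (O=C9–C1–C2(=O)–C3–C4(=O)–C5, a 1,3,5-tricarbonyl array with C9 shared by rings A and B), so both bonds are acyl–α-carbon (Claisen) bonds. Because C1 is quaternary, C9, C1, C2, C3 and the aroyl carbon can be stored as a pyran-2,4-dione whose lactone carbonyl is C9 and whose ring oxygen masks the C3 nucleophile.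
4. The pyrandione comes from a 4-hydroxy-6-aryl-2-pyrone (enol silane plus malonyl dichloride) by O-allylation, aromatic Claisen rearrangement (bond C1–C8) and asymmetric Tsuji–Trost prenylation, which sets C1, the only stereocentre carried into the key step. C5 then follows from the bridge and C7 from the shape of the bicycle.
5. Ring order: temporary pyranone ring, then ring A, then ring B (the last two in the key step, in which the pyranone ring is opened again).

Key step: step 10

The bisphosphine ligand of step 9 is used as the enantiomer that gives the (3R)-dione. TIPS stands for tri(propan-2-yl)silyl.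

**Route**

Step 1
Reactants: 1 1-(3-hydroxyphenyl)ethan-1-one
Product: 2 1-{3-[tri(propan-2-yl)silyloxy]phenyl}ethan-1-one
Conditions: TIPSCl (1.2 equiv), imidazole (2.5 equiv), DMF, 23 °C
Reagents that add atoms: chlorotri(propan-2-yl)silane, CC(C)[Si](Cl)(C(C)C)C(C)C
Why: Silylation of the phenol gives a bulky aryl silyl ether that should survive amide bases and zerovalent palladium and be cleaved by fluoride at the end.

Step 2
Reactants: 2 1-{3-[tri(propan-2-yl)silyloxy]phenyl}ethan-1-one
Product: 3 trimethyl[(1-{3-[tri(propan-2-yl)silyloxy]phenyl}ethenyl)oxy]silane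
Conditions: TMSOTf (1.3 equiv), Et3N (1.6 equiv), CH2Cl2, 0 °C
Reagents that add atoms: trimethylsilyl trifluoromethanesulfonate, C[Si](C)(C)OS(=O)(=O)C(F)(F)F
Why: Soft enolisation of the aryl methyl ketone should give the only possible (terminal) silyl enol ether.

Step 3
Reactants: 3 trimethyl[(1-{3-[tri(propan-2-yl)silyloxy]phenyl}ethenyl)oxy]silane; 4 propanedioyl dichloride
Product: 5 4-hydroxy-6-{3-[tri(propan-2-yl)silyloxy]phenyl}-2H-pyran-2-one
Conditions: 4 (1.05 equiv), Et2O, −78 to 23 °C
Reagents that add atoms: none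
Why: Pyrone synthesis from an enol silane and malonyl dichloride: C-acylation by one acid chloride, then ring closure of the enol oxygen on the second; the malonyl unit supplies C9, C1 and C2 of the target.

Step 4
Reactants: 6 diethyl 2-(propan-2-ylidene)propanedioate
Product: 7 2-(propan-2-ylidene)propane-1,3-diol
Conditions: iBu2AlH (4.5 equiv), CH2Cl2, −78 to 0 °C; aq KNaC4H4O6 work-up
Reagents that add atoms: none
Why: iBu2AlH should reduce both esters of the alkylidene malonate in the 1,2-sense because the tetrasubstituted β-carbon is shielded from conjugate hydride delivery.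

Step 5
Reactants: 7 2-(propan-2-ylidene)propane-1,3-diol
Product: 8 1-bromo-2-(bromomethyl)-3-methylbut-2-ene
Conditions: PBr3 (0.8 equiv), Et2O, 0 °C
Reagents that add atoms: phosphorus tribromide, BrP(Br)Br
Why: Bromination of the two primary allylic alcohols should proceed without allylic transposition, since the transposed bromide would be tertiary and less stable.

Step 6
Reactants: 9 ethyl 5-methylhex-4-enoate; 8 1-bromo-2-(bromomethyl)-3-methylbut-2-ene
Product: 10 ethyl 2-[2-(bromomethyl)-3-methylbut-2-en-1-yl]-5-methylhex-4-enoate (racemic)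
Conditions: LiN(iPr)2 (1.05 equiv), THF, −78 °C; enolate added to 8 (3 equiv), −78 to −20 °C
Reagents that add atoms: none
Why: Alkylation of the lithium ester enolate with an excess of the symmetric bis-allylic dibromide should stop at monoalkylation and makes bond C5–C6; C5 is formed racemic, which does not matter because it is enolised in step 10.

Step 7
Reactants: 5 4-hydroxy-6-{3-[tri(propan-2-yl)silyloxy]phenyl}-2H-pyran-2-one; 10 ethyl 2-[2-(bromomethyl)-3-methylbut-2-en-1-yl]-5-methylhex-4-enoate
Product: 11 ethyl 5-methyl-2-{3-methyl-2-[({2-oxo-6-[3-(TIPS-oxy)phenyl]-2H-pyran-4-yl}oxy)methyl]but-2-en-1-yl}hex-4-enoate (racemic)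
Conditions: K2CO3 (1.5 equiv), acetone, 56 °C
Reagents that add atoms: none
Why: O-Alkylation of a 4-hydroxy-2-pyrone at its hard O4 terminus with a primary allylic bromide is the usual entry to 4-allyloxy-pyrones for Claisen rearrangement.

Step 8
Reactants: 11 the 4-allyloxy-pyrone
Product: 12 ethyl 2-{3-[4-hydroxy-2-oxo-6-(3-(TIPS-oxy)phenyl)-2H-pyran-3-yl]-3-methyl-2-methylidenebutyl}-5-methylhex-4-enoate (racemic)
Conditions: PhNEt2, 130 °C; 1 M HCl wash
Reagents that add atoms: none
Why: Aromatic Claisen rearrangement: the [3,3] shift should join pyrone C3 to the CMe2 terminus (bond C1–C8) and leave the 1,1-disubstituted C7=CH2 alkene, while the amine solvent keeps the acidic hydroxypyrone from adding to that alkene.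

Step 9
Reactants: 12 the 3-tert-alkyl-4-hydroxy-pyrone; 13 3-methylbut-2-en-1-yl acetate
Product: 14 ethyl 5-methyl-2-{3-methyl-3-[(3R)-3-(3-methylbut-2-en-1-yl)-2,4-dioxo-6-(3-(TIPS-oxy)phenyl)-3,4-dihydro-2H-pyran-3-yl]-2-methylidenebutyl}hex-4-enoate (both epimers at the ester α-carbon)
Conditions: Pd2(dba)3·CHCl3 (2.5 mol%), trans-N,N'-bis[2-(diphenylphosphino)benzoyl]cyclohexane-1,2-diamine (7.5 mol%) of the handedness that delivers the (3R)-dione, 13 (1.3 equiv), Et3N (1.2 equiv), CH2Cl2, 23 °C
Reagents that add atoms: none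
Why: Tsuji–Trost asymmetric allylic alkylation of a prochiral cyclic β-keto lactone enolate: the pyronate should attack the CH2 terminus of the 1,1-dimethylallyl palladium complex, any O-prenyl ether re-ionises with zerovalent palladium and funnels to the C-prenyl dione, and the chiral ligand pocket selects the enantiotopic face so that C1 is set as (3R).

Step 10
Reactants: 14 the (3R)-pyran-2,4-dione
Product: 16 (1S,5S)-4-hydroxy-8,8-dimethyl-7-methylidene-1,5-bis(3-methylbut-2-en-1-yl)-3-{3-[tri(propan-2-yl)silyloxy]benzoyl}bicyclo[3.3.1]non-3-ene-2,9-dione, via ring A keto ester diketonate 15 (not isolated)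
Conditions: KN(SiMe3)2 (1.15 equiv), 18-crown-6 (1.2 equiv), THF, −78 to 23 °C; then 1 M HCl
Reagents that add atoms: none
Why: Proposed new method: KN(SiMe3)2 deprotonates the ester α-carbon C5, the crown-ether-separated enolate attacks the lactone carbonyl C9 of the vinylogous anhydride, the tetrahedral intermediate expels the ring oxygen as the β-diketonate 15, whose C3 then acylates itself with the C4 ester, and loss of ethoxide with irreversible deprotonation of the trione pulls the sequence forward. The closest known reaction types are the diketene annulation of enolates (acylation by an enol lactone that sets free a second enolate for ring closure), the Dieckmann condensation and the Claisen cyclisation of β-diketone carbanions onto esters. Ring A closes 6-(enolexo)-exo-trig at C5–C9 and ring B 6-(enolendo)-exo-trig at C3–C4. C5 is the only new stereocentre and is controlled by C1: the diketone arm on C1 is axial on the forming ring A, an open transition state with the enolate C–O antiperiplanar to the lactone C=O should put the ester carbon on the same face, and only that epimer can bridge, while the other cannot close ring B and can return through retro-Claisen opening by ethoxide. The step needs attack at C9 and not at the C2 ketone (addition at C2 is a reversible aldol, only addition at C9 can collapse), ring A before ring B (C3 is masked as the lactone enol ether until C5–C9 exists, so the eight-membered alternative cannot form) and C- over O-acylation of the diketonate (an enol lactone from O-acylation is reopened by ethoxide, the C-acyl trione is removed as its enolate).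

Step 11
Reactants: 17 5-bromo-2-methylpent-2-ene
Product: 18 6-methylhept-5-en-1-yne
Conditions: LiC≡CH·H2NCH2CH2NH2 (1.5 equiv), DMSO, 15 to 23 °C
Reagents that add atoms: lithium acetylide (as its ethane-1,2-diamine complex), [Li]C#C
Why: SN2 alkylation of the acetylide by the primary homoallylic bromide in DMSO.

Step 12
Reactants: 18 6-methylhept-5-en-1-yne
Product: 20 (1E)-1-iodo-2,6-dimethylhepta-1,5-diene, via alkenylalane 19 (not isolated)
Conditions: Me3Al (2 equiv), Cp2ZrCl2 (0.25 equiv), CH2Cl2, 0 to 23 °C; then I2 (1.2 equiv), THF, −30 to 0 °C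
Reagents that add atoms: trimethylaluminium, C[Al](C)C; iodine, II
Why: Negishi carboalumination adds methyl and aluminium syn across the terminal alkyne (methyl to the internal carbon), and iodinolysis with retention should give the (E)-vinyl iodide that carries the trisubstituted alkene geometry of the geranyl group.

Step 13
Reactants: 16 the 7-methylidene bicycle; 20 (1E)-1-iodo-2,6-dimethylhepta-1,5-diene
Product: 22 (1S,5S,7S)-7-[(2E)-3,7-dimethylocta-2,6-dien-1-yl]-4-hydroxy-8,8-dimethyl-1,5-bis(3-methylbut-2-en-1-yl)-3-{3-[tri(propan-2-yl)silyloxy]benzoyl}bicyclo[3.3.1]non-3-ene-2,9-dione, via alkylborane 21 (not isolated)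
Conditions: 9-BBN-H dimer (1.3 equiv), THF, 23 to 45 °C; then 20 (1.5 equiv), Pd(dppf)Cl2 (10 mol%), AsPh3 (10 mol%), 3 M aq K3PO4, DMF, 23 to 45 °C
Reagents that add atoms: none
Why: After the enol O–H is consumed as a boron chelate, 9-BBN-H should add to the 1,1-disubstituted exocyclic alkene faster than to the trisubstituted prenyl alkenes or the hindered ketones, with boron at CH2 and hydrogen delivered to C7 from the exo face because the endo face lies under ring B, which sets C7 with the side chain endo (7S); B-alkyl Suzuki–Miyaura coupling with 20 then retains the alkene geometry.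

Step 14
Reactants: 22 the silyl ether of the target
Product: 23 (1S,5S,7S)-7-[(2E)-3,7-dimethylocta-2,6-dien-1-yl]-4-hydroxy-3-(3-hydroxybenzoyl)-8,8-dimethyl-1,5-bis(3-methylbut-2-en-1-yl)bicyclo[3.3.1]non-3-ene-2,9-dione
Conditions: Bu4NF (2 equiv), AcOH (2 equiv), THF, 0 to 23 °C
Reagents that add atoms: none
Why: Fluoride cleaves the aryl silyl ether, and the acetic acid buffer should keep the enolised trione and the prenyl groups from base- or acid-induced cyclisation.

**Compound list**

1 | 1-(3-hydroxyphenyl)ethan-1-one | CC(=O)c1cccc(O)c1 | starting material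
2 | 1-{3-[tri(propan-2-yl)silyloxy]phenyl}ethan-1-one | CC(=O)c1cccc(O[Si](C(C)C)(C(C)C)C(C)C)c1 | intermediate
3 | trimethyl[(1-{3-[tri(propan-2-yl)silyloxy]phenyl}ethenyl)oxy]silane | C=C(O[Si](C)(C)C)c1cccc(O[Si](C(C)C)(C(C)C)C(C)C)c1 | intermediate
4 | propanedioyl dichloride (malonyl dichloride) | ClC(=O)CC(=O)Cl | starting material
5 | 4-hydroxy-6-{3-[tri(propan-2-yl)silyloxy]phenyl}-2H-pyran-2-one | O=C1C=C(O)C=C(c2cccc(O[Si](C(C)C)(C(C)C)C(C)C)c2)O1 | intermediate
6 | diethyl 2-(propan-2-ylidene)propanedioate | CCOC(=O)C(=C(C)C)C(=O)OCC | starting material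
7 | 2-(propan-2-ylidene)propane-1,3-diol | OCC(CO)=C(C)C | intermediate
8 | 1-bromo-2-(bromomethyl)-3-methylbut-2-ene | BrCC(CBr)=C(C)C | intermediate
9 | ethyl 5-methylhex-4-enoate | CCOC(=O)CCC=C(C)C | starting material
10 | ethyl 2-[2-(bromomethyl)-3-methylbut-2-en-1-yl]-5-methylhex-4-enoate (racemic) | CCOC(=O)C(CC=C(C)C)CC(CBr)=C(C)C | intermediate
11 | ethyl 5-methyl-2-{3-methyl-2-[({2-oxo-6-[3-(TIPS-oxy)phenyl]-2H-pyran-4-yl}oxy)methyl]but-2-en-1-yl}hex-4-enoate (racemic) | CCOC(=O)C(CC=C(C)C)CC(COC1=CC(=O)OC(c2cccc(O[Si](C(C)C)(C(C)C)C(C)C)c2)=C1)=C(C)C | intermediate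
12 | ethyl 2-{3-[4-hydroxy-2-oxo-6-(3-(TIPS-oxy)phenyl)-2H-pyran-3-yl]-3-methyl-2-methylidenebutyl}-5-methylhex-4-enoate (racemic) | CCOC(=O)C(CC=C(C)C)CC(=C)C(C)(C)C1=C(O)C=C(c2cccc(O[Si](C(C)C)(C(C)C)C(C)C)c2)OC1=O | intermediate
13 | 3-methylbut-2-en-1-yl acetate (prenyl acetate) | CC(=O)OCC=C(C)C | starting material
14 | ethyl 5-methyl-2-{3-methyl-3-[(3R)-3-(3-methylbut-2-en-1-yl)-2,4-dioxo-6-(3-(TIPS-oxy)phenyl)-3,4-dihydro-2H-pyran-3-yl]-2-methylidenebutyl}hex-4-enoate (both epimers at the ester α-carbon) | CCOC(=O)C(CC=C(C)C)CC(=C)C(C)(C)[C@@]1(CC=C(C)C)C(=O)OC(c2cccc(O[Si](C(C)C)(C(C)C)C(C)C)c2)=CC1=O | intermediate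
15 | ethyl (1R,3R)-4,4-dimethyl-5-methylidene-1,3-bis(3-methylbut-2-en-1-yl)-2-oxo-3-{3-oxo-3-[3-(TIPS-oxy)phenyl]propanoyl}cyclohexane-1-carboxylate (formed in the flask as its potassium diketonate, drawn neutral) | C=C1C[C@](C(=O)OCC)(CC=C(C)C)C(=O)[C@@](CC=C(C)C)(C(=O)CC(=O)c2cccc(O[Si](C(C)C)(C(C)C)C(C)C)c2)C1(C)C | intermediate
16 | (1S,5S)-4-hydroxy-8,8-dimethyl-7-methylidene-1,5-bis(3-methylbut-2-en-1-yl)-3-{3-[tri(propan-2-yl)silyloxy]benzoyl}bicyclo[3.3.1]non-3-ene-2,9-dione (drawn as the C4 enol) | C=C1C[C@]2(CC=C(C)C)C(=O)[C@@](CC=C(C)C)(C(=O)C(C(=O)c3cccc(O[Si](C(C)C)(C(C)C)C(C)C)c3)=C2O)C1(C)C | intermediate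
17 | 5-bromo-2-methylpent-2-ene | BrCCC=C(C)C | starting material
18 | 6-methylhept-5-en-1-yne | C#CCCC=C(C)C | intermediate
19 | [(1E)-2,6-dimethylhepta-1,5-dien-1-yl]dimethylalumane (formed in the flask) | C[Al](C)/C=C(\C)CCC=C(C)C | intermediate
20 | (1E)-1-iodo-2,6-dimethylhepta-1,5-diene | I/C=C(\C)CCC=C(C)C | intermediate
21 | (1S,5S,7S)-7-[(9-borabicyclo[3.3.1]nonan-9-yl)methyl]-4-[(9-borabicyclo[3.3.1]nonan-9-yl)oxy]-8,8-dimethyl-1,5-bis(3-methylbut-2-en-1-yl)-3-{3-[tri(propan-2-yl)silyloxy]benzoyl}bicyclo[3.3.1]non-3-ene-2,9-dione (formed in the flask) | C(B4C5CCCC4CCC5)[C@H]1C[C@]2(CC=C(C)C)C(=O)[C@@](CC=C(C)C)(C(=O)C(C(=O)c3cccc(O[Si](C(C)C)(C(C)C)C(C)C)c3)=C2OB6C7CCCC6CCC7)C1(C)C | intermediate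
22 | (1S,5S,7S)-7-[(2E)-3,7-dimethylocta-2,6-dien-1-yl]-4-hydroxy-8,8-dimethyl-1,5-bis(3-methylbut-2-en-1-yl)-3-{3-[tri(propan-2-yl)silyloxy]benzoyl}bicyclo[3.3.1]non-3-ene-2,9-dione | CC(C)=CCC/C(C)=C/C[C@H]1C[C@]2(CC=C(C)C)C(=O)[C@@](CC=C(C)C)(C(=O)C(C(=O)c3cccc(O[Si](C(C)C)(C(C)C)C(C)C)c3)=C2O)C1(C)C | intermediate
23 | (1S,5S,7S)-7-[(2E)-3,7-dimethylocta-2,6-dien-1-yl]-4-hydroxy-3-(3-hydroxybenzoyl)-8,8-dimethyl-1,5-bis(3-methylbut-2-en-1-yl)bicyclo[3.3.1]non-3-ene-2,9-dione | CC(C)=CCC/C(C)=C/C[C@H]1C[C@]2(CC=C(C)C)C(=O)[C@@](CC=C(C)C)(C(=O)C(C(=O)c3cccc(O)c3)=C2O)C1(C)C | target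

**Summary**

Total step count: 14. Longest linear sequence: 9 steps (steps 1, 2, 3, 7, 8, 9, 10, 13 and 14; the branch through steps 4, 5 and 6 is equally long).

Steps most likely to fail:

Step 10. The enolate may close ring A to the C5 epimer that cannot bridge, or the diketonate may fail to C-acylate the hindered ester, so that the sequence stalls at the ring A stage or at the O-acyl enol lactone; attack of the amide base on the vinylogous anhydride is a further loss channel. The fallback uses known chemistry and runs the two closures separately. It sets out from 14: catalytic EtONa in EtOH at 0 °C opens the enol lactone to the acyclic diethyl ester β-diketone F1. LiN(iPr)2 (2.2 equiv, the first equivalent forming the diketonate) in THF at −78 to 0 °C then effects a kinetic Dieckmann condensation to the ring A keto ester 15, which is isolated. KOtBu in THF at 23 to 50 °C closes ring B by an equilibrating intramolecular Claisen condensation, and the route is rejoined at 16.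

Step 9. C-Allylation at the carbon flanked by the quaternary C8 may stall at the O-prenyl ether, the ligand may discriminate the two faces of the pyronate poorly, and reversible ionisation of the product by zerovalent palladium could erode the enantiomeric purity. The fallback sets out from 12: prenylation with 13 under the small achiral catalyst Pd(PPh3)4 (Et3N, THF, 50 °C) should give the racemic dione, which is resolved by preparative chromatography on a chiral stationary phase. The (3R)-enantiomer is 14, where the route is rejoined; the (3S)-enantiomer F2 is set aside.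

Step 13. The axial methyl group on C8 may slow the hydroboration so that carbonyl reduction or endo-face addition competes, and transfer of the β-branched alkyl group from boron to palladium may be slow enough for protodeboronation to take over. The fallback sets out from the alkylborane 21: oxidation with NaBO3·4H2O (THF/H2O, 23 °C) should give the 7-endo hydroxymethyl compound F3, whose primary hydroxyl is converted faster than the hindered, hydrogen-bonded enol by PPh3, I2 and imidazole (CH2Cl2, 0 °C) into the primary iodide F4. A reductive cross-electrophile coupling of F4 with 20 (NiBr2(dme), 4,4'-di-tert-butyl-2,2'-bipyridine, Mn powder, DMA, 40 °C), which proceeds through an alkyl radical and is insensitive to β-branching, rejoins the route at 22.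

**Further compounds**

F1 | step 10 | ethyl 2-{3-[(3R)-3-(ethoxycarbonyl)-6-methyl-2,4-dioxo-1-(3-(TIPS-oxy)phenyl)hept-5-en-3-yl]-3-methyl-2-methylidenebutyl}-5-methylhex-4-enoate, the acyclic diethyl ester β-diketone | CCOC(=O)C(CC=C(C)C)CC(=C)C(C)(C)[C@@](CC=C(C)C)(C(=O)OCC)C(=O)CC(=O)c1cccc(O[Si](C(C)C)(C(C)C)C(C)C)c1
F2 | step 9 | (3S)-enantiomer of 14 at the pyrandione carbon | CCOC(=O)C(CC=C(C)C)CC(=C)C(C)(C)[C@]1(CC=C(C)C)C(=O)OC(c2cccc(O[Si](C(C)C)(C(C)C)C(C)C)c2)=CC1=O
F3 | step 13 | (1S,5S,7S)-4-hydroxy-7-(hydroxymethyl)-8,8-dimethyl-1,5-bis(3-methylbut-2-en-1-yl)-3-{3-[tri(propan-2-yl)silyloxy]benzoyl}bicyclo[3.3.1]non-3-ene-2,9-dione | OC[C@H]1C[C@]2(CC=C(C)C)C(=O)[C@@](CC=C(C)C)(C(=O)C(C(=O)c3cccc(O[Si](C(C)C)(C(C)C)C(C)C)c3)=C2O)C1(C)C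
F4 | step 13 | (1S,5S,7S)-4-hydroxy-7-(iodomethyl)-8,8-dimethyl-1,5-bis(3-methylbut-2-en-1-yl)-3-{3-[tri(propan-2-yl)silyloxy]benzoyl}bicyclo[3.3.1]non-3-ene-2,9-dione | IC[C@H]1C[C@]2(CC=C(C)C)C(=O)[C@@](CC=C(C)C)(C(=O)C(C(=O)c3cccc(O[Si](C(C)C)(C(C)C)C(C)C)c3)=C2O)C1(C)C
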